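The benzene ring of the target carries methoxy groups on C1 and C3 and its only carbon substituent on C5, the pattern of a 5-alkylcyclohexane-1,3-dione after dehydrogenation and O-methylation. The ring is therefore built last, on the end of the finished 10-phenyldecyl chain, by a [3+3] Michael–Claisen annulation: dimethyl malonate adds to the β-carbon of (E)-14-phenyltetradec-3-en-2-one (ring bond C4–C5) and the methyl ketone enolate then acylates on a malonate ester (ring bond C2–C3), closing the carbocycle with both oxygens in place in one operation. The methyl enone comes from a Li2CuCl4-catalysed alkyl–alkyl coupling and a cross-metathesis; hydrolysis–decarboxylation and iodine–methanol aromatization complete the route.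

Key step: step 3

Remark: the target has no stereocentre; the 1,3-dicarbonyl compounds 8, 9 and 10 are drawn as keto tautomers although they should exist largely as enols, and the double-bond geometry of 5 and the ring stereocentres of 8 are lost later.

Step 1
Reactants: 1 10-bromodec-1-ene; 2 2-phenylethylmagnesium chloride
Product: 3 12-phenyldodec-1-ene
Conditions: 2 (1.3 equiv), Li2CuCl4 (3 mol%), THF, −10 °C to rt
Reagents that add atoms: none
Why: Kochi-type cross-coupling of a primary alkyl Grignard reagent with a primary alkyl bromide under cuprate catalysis is fast at low temperature, forms the C(sp3)–C(sp3) bond cleanly and leaves the remote terminal alkene untouched.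

Step 2
Reactants: 3 12-phenyldodec-1-ene; 4 but-3-en-2-one (methyl vinyl ketone)
Product: 5 (E)-14-phenyltetradec-3-en-2-one
Conditions: 4 (3 equiv), second-generation Grubbs catalyst (2 mol%), CH2Cl2, 40 °C
Reagents that add atoms: none
Why: Olefin cross-metathesis between a terminal alkene that homodimerizes readily and an electron-poor enone that does not is a selective pairing, loss of ethene drives it, and the conjugated product should form as the thermodynamically preferred E isomer, whose geometry is in any case erased in step 3.

Step 3
Reactants: 5 (E)-14-phenyltetradec-3-en-2-one; 6 dimethyl malonate
Product: 8 methyl 2,4-dioxo-6-(10-phenyldecyl)cyclohexane-1-carboxylate, via dimethyl 2-(2-oxo-14-phenyltetradecan-4-yl)propanedioate 7 (not isolated)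
Conditions: 6 (1.2 equiv), NaOMe (1.3 equiv), MeOH, reflux; then aq HCl, 0 °C
Reagents that add atoms: none
Why: Sodium methoxide generates the malonate anion, which adds to the β-carbon of enone 5 (Michael addition, ring bond C4–C5) to give 7; under the equilibrating conditions the ketone of 7 is deprotonated at its CH3 group and this enolate acylates on one malonate ester carbonyl with loss of methoxide (Claisen condensation of the Dieckmann type, ring bond C2–C3). The closest known reaction type is the classical malonate–enone synthesis of dihydroresorcinols such as dimedone. The one ring is closed in a 6-(enolendo)-exo-trig mode, a favoured closure in which the enolate carbon attacks an ester carbonyl whose C=O bond lies outside the forming ring. Two stereocentres arise (C1 and C6 of 8) without control, which is acceptable because C1 loses its ester in step 4 and both carbons become aromatic in step 5. The step needs conjugate rather than carbonyl addition and closure through the methyl rather than the internal α-CH2 group: the soft, stabilized malonate anion adds 1,2 only reversibly, closure through the internal carbon would give a strained four-membered ring, and the six-membered product is withdrawn from all equilibria as its doubly stabilized 1,3-dicarbonyl enolate. Methoxide in methanol matches the methyl esters, so ester exchange changes nothing.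

Step 4
Reactants: 8 methyl 2,4-dioxo-6-(10-phenyldecyl)cyclohexane-1-carboxylate
Product: 10 5-(10-phenyldecyl)cyclohexane-1,3-dione, via 2,4-dioxo-6-(10-phenyldecyl)cyclohexane-1-carboxylic acid 9 (not isolated)
Conditions: NaOH, H2O/1,4-dioxane, 90 °C; then HCl to pH 1, 90 °C (−CO2)
Reagents that add atoms: none
Why: Saponification of the methyl ester proceeds while the ring is shielded from retro-Claisen cleavage as its dione enolate, and on acidification and warming the β-keto acid 9 loses CO2 through the usual cyclic six-membered transition state (ester hydrolysis followed by β-keto acid decarboxylation, as in the dimedone preparation).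

Step 5
Reactants: 10 5-(10-phenyldecyl)cyclohexane-1,3-dione
Product: 12 1,3-dimethoxy-5-(10-phenyldecyl)benzene, via 3-methoxy-5-(10-phenyldecyl)cyclohex-2-en-1-one 11 (not isolated)
Conditions: I2 (2 equiv), MeOH, reflux
Reagents that add atoms: methanol (CO)
Why: Iodine–methanol oxidative aromatization of a cyclohexane-1,3-dione: hydrogen iodide formed in the flask catalyses conversion of 10 into vinylogous ester 11 and on to its dienol ether, α-iodination and loss of HI then give the arene with both oxygens already methylated, and because C5 carries the only substituent the two carbonyls are equivalent while the saturated chain and the unactivated phenyl ring are inert to iodine.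

Compound list
1 | 10-bromodec-1-ene | C=CCCCCCCCCBr | starting material
2 | 2-phenylethylmagnesium chloride | Cl[Mg]CCc1ccccc1 | starting material
3 | 12-phenyldodec-1-ene | C=CCCCCCCCCCCc1ccccc1 | intermediate
4 | but-3-en-2-one (methyl vinyl ketone) | CC(=O)C=C | starting material
5 | (E)-14-phenyltetradec-3-en-2-one | CC(=O)/C=C/CCCCCCCCCCc1ccccc1 | intermediate
6 | dimethyl malonate | COC(=O)CC(=O)OC | starting material
7 | dimethyl 2-(2-oxo-14-phenyltetradecan-4-yl)propanedioate (racemic; not isolated) | COC(=O)C(C(=O)OC)C(CC(C)=O)CCCCCCCCCCc1ccccc1 | intermediate
8 | methyl 2,4-dioxo-6-(10-phenyldecyl)cyclohexane-1-carboxylate (mixture of diastereomers and enol tautomers) | COC(=O)C1C(=O)CC(=O)CC1CCCCCCCCCCc1ccccc1 | intermediate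
9 | 2,4-dioxo-6-(10-phenyldecyl)cyclohexane-1-carboxylic acid (not isolated) | OC(=O)C1C(=O)CC(=O)CC1CCCCCCCCCCc1ccccc1 | intermediate
10 | 5-(10-phenyldecyl)cyclohexane-1,3-dione | O=C1CC(=O)CC(CCCCCCCCCCc2ccccc2)C1 | intermediate
11 | 3-methoxy-5-(10-phenyldecyl)cyclohex-2-en-1-one (racemic; not isolated) | COC1=CC(=O)CC(CCCCCCCCCCc2ccccc2)C1 | intermediate
12 | 1,3-dimethoxy-5-(10-phenyldecyl)benzene | COc1cc(CCCCCCCCCCc2ccccc2)cc(OC)c1 | target

Total step count: 5 steps.
Longest linear sequence: 5 steps (1 → 3 → 5 → 8 → 10 → 12).

Steps most likely to fail

Step 3 (key step). Base-induced self-condensation or oligomerization of the enolizable enone may outrun the Michael addition, or the sequence may stall at the open-chain adduct because the Claisen closure is reversible. The fallback brings the arene in ready-made instead of building it. It sets out from bromide 1: Li2CuCl4-catalysed coupling with phenylmagnesium bromide in THF should give 10-phenyldec-1-ene F1. Hydroboration with 9-BBN-H in THF then gives 9-(10-phenyldecyl)-9-borabicyclo[3.3.1]nonane F2. This is coupled in the same flask with 1-bromo-3,5-dimethoxybenzene (PdCl2(dppf), K3PO4, THF/H2O, 65 °C; B-alkyl Suzuki–Miyaura coupling), and the fallback comes back to the route at target 12.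

Step 5. O-Methylation may lag behind dehydrogenation, so that partly methylated phenolic material results, or the electron-rich ring may be iodinated once it has formed. The fallback separates the two events and sets out from dione 10. Catalytic dehydrogenation over Pd/C in refluxing mesitylene under a nitrogen sweep, the reaction type used to make resorcinol from cyclohexane-1,3-dione, should give 5-(10-phenyldecyl)benzene-1,3-diol F3. Williamson methylation (MeI, K2CO3, acetone, reflux) then comes back to the route at target 12.

Step 2. Metal hydride species formed as the catalyst decays may move the terminal double bond along the chain before metathesis, which would give chain-shortened enones that are hard to separate, and self-metathesis of 3 may compete. The fallback is an olefination with fixed chain length and sets out from alkene 3. Ozonolysis (O3, CH2Cl2, −78 °C) gives the secondary ozonide 3-(10-phenyldecyl)-1,2,4-trioxolane F4, which is reduced in the flask with PPh3 to 11-phenylundecanal F5. Wittig reaction of F5 with the stabilized ylide 1-(triphenylphosphoranylidene)propan-2-one (toluene, 80 °C) should give the E enone and comes back to the route at compound 5.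

Further compounds
F1 | step 3 | 10-phenyldec-1-ene | C=CCCCCCCCCc1ccccc1
F2 | step 3 | 9-(10-phenyldecyl)-9-borabicyclo[3.3.1]nonane | c1ccccc1CCCCCCCCCCB1C2CCCC1CCC2
F3 | step 5 | 5-(10-phenyldecyl)benzene-1,3-diol | Oc1cc(O)cc(CCCCCCCCCCc2ccccc2)c1
F4 | step 2 | 3-(10-phenyldecyl)-1,2,4-trioxolane | C1OC(CCCCCCCCCCc2ccccc2)OO1
F5 | step 2 | 11-phenylundecanal | O=CCCCCCCCCCCc1ccccc1
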